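**Retrosynthetic overview**
- The aryl ester C–O bond between O4 of ring A (the benzoic acid ring) and the carbonyl carbon of ring B is cut. This gives phenol 13, with its acid masked as a benzyl ester, and acid chloride 19. The benzyl group is removed last by hydrogenolysis.
- The strategy rests on ring A, where C6–OMe, C1–CO2H and C2–heptyl sit on three neighbouring carbons. This is the pattern left when a nucleophile and then an electrophile add across C1≡C2 of a 3-methoxybenzyne. Both C–C bonds are cut together, back to aryl fluoride 3, heptyllithium 5 and CO2 6, with O4 carried as a triisopropylsilyl ether.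
- The ring B acid comes from olivetol by O-methylation, Vilsmeier–Haack formylation and Pinnick oxidation.
- No ring is formed in the route, because both benzene rings are bought intact.

Key step: step 3

Remark: ring A is numbered as in the target (C1 carboxyl, C2 heptyl, C4 oxygen, C6 methoxy). The target has no stereocentre. Heptyllithium 5 is made as a titrated stock solution, and this is counted as a step.

**Step 1**
Reactants: 1 3-fluoro-5-methoxyphenol; 2 triisopropylsilyl chloride
Product: 3 (3-fluoro-5-methoxyphenoxy)tri(propan-2-yl)silane
Conditions: 2 (1.1 equiv), imidazole (2 equiv), DMF, rt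
Reagents that add atoms: triisopropylsilyl chloride 2, CC(C)[Si](Cl)(C(C)C)C(C)C
Why: Imidazole-promoted silyl ether formation at the only hydroxyl group is reliable for phenols, and the triisopropylsilyl group is chosen because it withstands alkyllithiums and shields its two ortho positions in step 3.

**Step 2**
Reactants: 4 1-bromoheptane
Product: 5 heptyllithium (solution in Et2O, titrated and used the same day)
Conditions: Li wire (ca. 1% Na, 2.2 equiv), Et2O, −10 °C, Ar; filter under Ar, titrate
Reagents that add atoms: lithium metal, [Li]
Why: Reductive lithiation of a primary alkyl bromide with lithium metal in ether is the standard direct synthesis of n-alkyllithiums, and the low temperature holds back Wurtz coupling.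

**Step 3**
Reactants: 3 (3-fluoro-5-methoxyphenoxy)tri(propan-2-yl)silane; 5 heptyllithium; 6 carbon dioxide
Product: 11 2-heptyl-6-methoxy-4-[(triisopropylsilyl)oxy]benzoic acid, via 2-lithio aryl fluoride 7 (not isolated), via 3-methoxy-5-(triisopropylsilyloxy)benzyne 8 (not isolated), via 2-heptyl-6-methoxyaryllithium 9 (not isolated), via lithium carboxylate 10 (not isolated)
Conditions: 5 (3 equiv), THF/Et2O (dilute), −78 °C, 1 h; −78 → −25 °C, 2 h; recool to −78 °C and cannulate onto excess solid CO2 6 in Et2O; 1 M HCl, 0 °C
Reagents that add atoms: heptyllithium 5, [Li]CCCCCCC; carbon dioxide 6, O=C=O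
Why: Heptyllithium first removes the proton on the carbon between C–F and C–OMe of 3 (directed ortho-metalation) to give 7, which loses LiF on warming to form aryne 8; a second heptyllithium adds across the strained triple bond (aryne carbolithiation) and the resulting aryllithium 9 is carboxylated, so the C2–heptyl and C1–CO2H bonds of ring A arise in one flask. The closest known reaction type is the tandem addition of n-alkyllithiums to the 3-methoxybenzyne released from 3-fluoroanisole followed by a CO2 quench, an established entry to 6-alkyl-2-methoxybenzoic acids. No ring is closed and no stereocentre is created. Two selectivities are needed: deprotonation between F and OMe rather than at either carbon next to the silyl ether, which the bulky and poorly coordinating triisopropylsilyloxy group secures by blocking both of its ortho positions, and attack at the aryne carbon remote from methoxy, which follows because the sigma-withdrawing C–O bond polarises the aryne so that charge builds up on the carbon next to oxygen, where lithium is also held by the methoxy lone pair. The silyloxy group lies one position further from the triple bond, exerts only a weak opposing inductive bias and should not overturn this preference. Excess 5 and dilution keep 7 and 9 from competing as nucleophiles for 8, and inverse addition to a large excess of CO2 at −78 °C suppresses ketone formation from 10.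

**Step 4**
Reactants: 11 2-heptyl-6-methoxy-4-[(triisopropylsilyl)oxy]benzoic acid
Product: 12 benzyl 2-heptyl-6-methoxy-4-[(triisopropylsilyl)oxy]benzoate
Conditions: BnBr (1.2 equiv), KHCO3 (1.5 equiv), DMF, rt → 40 °C
Reagents that add atoms: benzyl bromide, BrCc1ccccc1
Why: O-Alkylation of the carboxylate (SN2 on benzyl bromide) takes place away from the crowded acyl carbon, so the two ortho substituents do not slow it, and the weak base KHCO3 leaves the aryl silyl ether intact.

**Step 5**
Reactants: 12 benzyl 2-heptyl-6-methoxy-4-[(triisopropylsilyl)oxy]benzoate
Product: 13 benzyl 2-heptyl-4-hydroxy-6-methoxybenzoate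
Conditions: Bu4NF (1.1 equiv), AcOH (1.1 equiv), THF, 0 °C
Reagents that add atoms: none
Why: Fluoride-induced desilylation, driven by the strong Si–F bond, frees the phenol, and the acetic acid buffer keeps the medium from becoming basic enough to touch the benzyl ester.

**Step 6**
Reactants: 14 olivetol (5-pentylbenzene-1,3-diol)
Product: 15 1,3-dimethoxy-5-pentylbenzene
Conditions: MeI (2.5 equiv), K2CO3 (3 equiv), acetone, reflux
Reagents that add atoms: iodomethane, CI
Why: Williamson ether synthesis on both phenolic hydroxyls of a resorcinol proceeds on oxygen with a carbonate base in acetone.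

**Step 7**
Reactants: 15 1,3-dimethoxy-5-pentylbenzene
Product: 17 2,4-dimethoxy-6-pentylbenzaldehyde, via aryl iminium chloride 16 (not isolated)
Conditions: POCl3 (1.5 equiv), DMF, 0 °C → 60 °C; then ice–H2O, rt
Reagents that add atoms: N,N-dimethylformamide, CN(C)C=O; water, O
Why: Vilsmeier–Haack formylation attacks the carbon that is para to one methoxy and ortho to the other (two such sites, equivalent by symmetry), the usual outcome for 5-alkylresorcinol dimethyl ethers, and not the carbon between the two methoxy groups, so the formyl group ends up next to the pentyl chain.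

**Step 8**
Reactants: 17 2,4-dimethoxy-6-pentylbenzaldehyde
Product: 18 2,4-dimethoxy-6-pentylbenzoic acid
Conditions: NaClO2 (1.5 equiv), NaH2PO4 (2 equiv), 2-methyl-2-butene (10 equiv), t-BuOH/H2O, rt
Reagents that add atoms: sodium chlorite, [Na+].[O-]Cl=O
Why: Pinnick oxidation converts the aldehyde into the acid under buffered conditions, and 2-methyl-2-butene traps the hypochlorous acid that would otherwise chlorinate the electron-rich ring.

**Step 9**
Reactants: 18 2,4-dimethoxy-6-pentylbenzoic acid
Product: 19 2,4-dimethoxy-6-pentylbenzoyl chloride (used crude)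
Conditions: (COCl)2 (1.5 equiv), DMF (cat.), CH2Cl2, 0 °C → rt; evaporate
Reagents that add atoms: oxalyl chloride, ClC(=O)C(=O)Cl
Why: DMF-catalysed acid chloride formation with oxalyl chloride runs at room temperature and gives only gaseous by-products, so crude 19 can be used at once.

**Step 10**
Reactants: 13 benzyl 2-heptyl-4-hydroxy-6-methoxybenzoate; 19 2,4-dimethoxy-6-pentylbenzoyl chloride
Product: 20 benzyl 4-[(2,4-dimethoxy-6-pentylbenzoyl)oxy]-2-heptyl-6-methoxybenzoate
Conditions: 19 (1.2 equiv), Et3N (2 equiv), DMAP (0.2 equiv), CH2Cl2, 0 °C → rt
Reagents that add atoms: none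
Why: DMAP-catalysed acylation of an unhindered and fairly acidic phenol (both carbons ortho to O4 carry hydrogen) by an acid chloride is a standard aryl ester synthesis, and the benzyl ester keeps the ring A acid from forming mixed anhydrides.

**Step 11**
Reactants: 20 benzyl 4-[(2,4-dimethoxy-6-pentylbenzoyl)oxy]-2-heptyl-6-methoxybenzoate
Product: 21 4-[(2,4-dimethoxy-6-pentylbenzoyl)oxy]-2-heptyl-6-methoxybenzoic acid (target, CNP0206304.0)
Conditions: H2 (1 atm), 10% Pd/C, EtOAc, rt
Reagents that add atoms: none
Why: Catalytic hydrogenolysis cleaves only the benzylic C–O bond and leaves the aryl ester, the methyl ethers and both arenes untouched, and the non-nucleophilic solvent excludes transesterification of the depside link.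

**Compound list**
1 | 3-fluoro-5-methoxyphenol | COc1cc(O)cc(F)c1 | starting material
2 | triisopropylsilyl chloride | CC(C)[Si](Cl)(C(C)C)C(C)C | starting material
3 | (3-fluoro-5-methoxyphenoxy)tri(propan-2-yl)silane | COc1cc(F)cc(O[Si](C(C)C)(C(C)C)C(C)C)c1 | intermediate
4 | 1-bromoheptane | CCCCCCCBr | starting material
5 | heptyllithium | [Li]CCCCCCC | intermediate
6 | carbon dioxide | O=C=O | starting material
7 | {2-fluoro-6-methoxy-4-[(triisopropylsilyl)oxy]phenyl}lithium | COc1cc(O[Si](C(C)C)(C(C)C)C(C)C)cc(F)c1[Li] | intermediate
8 | 3-methoxy-5-[(triisopropylsilyl)oxy]benzyne | COC1=CC(O[Si](C(C)C)(C(C)C)C(C)C)=CC#C1 | intermediate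
9 | {2-heptyl-6-methoxy-4-[(triisopropylsilyl)oxy]phenyl}lithium | CCCCCCCc1cc(O[Si](C(C)C)(C(C)C)C(C)C)cc(OC)c1[Li] | intermediate
10 | lithium 2-heptyl-6-methoxy-4-[(triisopropylsilyl)oxy]benzoate | CCCCCCCc1cc(O[Si](C(C)C)(C(C)C)C(C)C)cc(OC)c1C(=O)[O-].[Li+] | intermediate
11 | 2-heptyl-6-methoxy-4-[(triisopropylsilyl)oxy]benzoic acid | CCCCCCCc1cc(O[Si](C(C)C)(C(C)C)C(C)C)cc(OC)c1C(=O)O | intermediate
12 | benzyl 2-heptyl-6-methoxy-4-[(triisopropylsilyl)oxy]benzoate | CCCCCCCc1cc(O[Si](C(C)C)(C(C)C)C(C)C)cc(OC)c1C(=O)OCc2ccccc2 | intermediate
13 | benzyl 2-heptyl-4-hydroxy-6-methoxybenzoate | CCCCCCCc1cc(O)cc(OC)c1C(=O)OCc2ccccc2 | intermediate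
14 | olivetol (5-pentylbenzene-1,3-diol) | CCCCCc1cc(O)cc(O)c1 | starting material
15 | 1,3-dimethoxy-5-pentylbenzene | CCCCCc1cc(OC)cc(OC)c1 | intermediate
16 | [(2,4-dimethoxy-6-pentylphenyl)methylidene]dimethylammonium chloride | CCCCCc1cc(OC)cc(OC)c1C=[N+](C)C.[Cl-] | intermediate
17 | 2,4-dimethoxy-6-pentylbenzaldehyde | CCCCCc1cc(OC)cc(OC)c1C=O | intermediate
18 | 2,4-dimethoxy-6-pentylbenzoic acid | CCCCCc1cc(OC)cc(OC)c1C(=O)O | intermediate
19 | 2,4-dimethoxy-6-pentylbenzoyl chloride | CCCCCc1cc(OC)cc(OC)c1C(=O)Cl | intermediate
20 | benzyl 4-[(2,4-dimethoxy-6-pentylbenzoyl)oxy]-2-heptyl-6-methoxybenzoate | CCCCCCCc1cc(OC(=O)c2c(CCCCC)cc(OC)cc2OC)cc(OC)c1C(=O)OCc3ccccc3 | intermediate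
21 | 4-[(2,4-dimethoxy-6-pentylbenzoyl)oxy]-2-heptyl-6-methoxybenzoic acid | CCCCCCCc1cc(OC(=O)c2c(CCCCC)cc(OC)cc2OC)cc(OC)c1C(=O)O | target

**Step count**
- Total step count: 11.
- Longest linear sequence: 6 steps (steps 1, 3, 4, 5, 10, 11). The ring B branch (steps 6, 7, 8, 9, 10, 11) and the heptyl branch (steps 2, 3, 4, 5, 10, 11) are equally long.

**Steps most likely to fail**

1. **Step 3.**
   - Risk: the aryllithiums 7 and 9 may compete with 5 for aryne 8 and give biaryl coupling. Regiocontrol may also be eroded, either in the deprotonation or in the addition to the aryne.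
   - Fallback: the two C–C bonds are made one after the other, without an aryne. Setting out from 3, lithiation with s-BuLi in THF is held at −78 °C and quenched with CO2 before any LiF is lost. This should give 2-fluoro-6-methoxy-4-[(triisopropylsilyl)oxy]benzoic acid F1, which can be freed of any regioisomer at this stage. Treating it with heptyllithium 5 (over 2 equiv, THF, −78 °C → −30 °C) first deprotonates the acid. It then displaces the fluoride ortho to the lithium carboxylate by addition–elimination, the carboxylate-assisted nucleophilic aromatic substitution known for unprotected 2-fluorobenzoic acids with organolithiums. The sequence comes back to the route at 11.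

2. **Step 10.**
   - Risk: acyl transfer at the doubly ortho-substituted carbonyl of 19 may be slow, so that hydrolysis or decomposition of the acid chloride outruns ester formation.
   - Fallback: step 9 is skipped and the mode of activation is changed. Setting out from acid 18 together with phenol 13, trifluoroacetic anhydride in toluene at rt forms 2,4-dimethoxy-6-pentylbenzoic trifluoroacetic anhydride F2 in the flask. This mixed anhydride ionises readily towards the electron-rich acylium ion, which is not sensitive to ortho crowding, and it acylates 13 in the classical depside condensation. The sequence comes back to the route at 20.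

3. **Step 2.**
   - Risk: Wurtz coupling at the lithium surface and slow ether cleavage may lower the titre and make it uncertain, which upsets the stoichiometry on which step 3 depends.
   - Fallback: setting out from 4, Finkelstein exchange (NaI, acetone, reflux) gives 1-iodoheptane F3. Iodine–lithium exchange with t-BuLi (2.1 equiv) in pentane/Et2O at −78 °C then delivers a homogeneous solution of the alkyllithium without a metal surface. The sequence comes back to the route at 5.

**Further compounds**
F1 | step 3 | 2-fluoro-6-methoxy-4-[(triisopropylsilyl)oxy]benzoic acid | COc1cc(O[Si](C(C)C)(C(C)C)C(C)C)cc(F)c1C(=O)O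
F2 | step 10 | 2,4-dimethoxy-6-pentylbenzoic trifluoroacetic anhydride | CCCCCc1cc(OC)cc(OC)c1C(=O)OC(=O)C(F)(F)F
F3 | step 2 | 1-iodoheptane | CCCCCCCI
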